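The trans-decalin is cut at C8–C9 and C5–C10. Ring B (C5–C10) is read as the cyclohexene of a [4+2] between a C5=C6–C7=C8 2-silyloxydiene and a C9=C10 (E)-enoate. Ring A (C1–C5, C10) is closed by the C1–C4 tether that carries the C3 silyl ether and the C4 gem-dimethyl group. One thermal intramolecular Diels–Alder reaction of an acyclic triene therefore builds both rings, the quaternary C10 and C5, C8 and C9. It leaves a C7 enol ether for the C7=C8 alkene and a C11 ester for the C11–C15 side chain. C3, the only earlier stereocentre, is set by asymmetric reverse prenylation and steers the cycloaddition.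

Key step: step 7

Remarks on the chemistry.
- Labdane numbering is used throughout: C17 is the methyl on C8, C20 the methyl on C10. TBS = tert-butyldimethylsilyl, Ipc = isopinocampheyl.
- The target is read as the ent-labdane (3R,5S,9R,10S), 13E, esterified at C15 with 32-hydroxydotriacontanoic acid.
- The (2E,6R,8E,10Z) triene and its cycloadduct were checked centre by centre against the target; C3, C5, C9 and C10 of the adduct coincide with it, so no structure was altered.
- The triene is prepared as the single 10Z enol ether (C17 outside; the 10E isomer would not cyclise) and is purified and heated acid-free.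
- Centres formed as mixtures and removed later (C8 of 9, C11 of 28) are drawn without configuration.
- Prenylmagnesium chloride (THF solution), (−)-Ipc2BOMe, diethyl (2-oxobutyl)phosphonate, 16-bromohexadecan-1-ol and 16-bromohexadecanoic acid are assumed to be purchased.

Step 1
Reactants: 1 methyl geranate [methyl (2E)-3,7-dimethylocta-2,6-dienoate]
Product: 3 methyl (2E)-3-methyl-6-oxohex-2-enoate, via ozonide 2 (not isolated)
Conditions: O3, CH2Cl2, −78 °C (Sudan Red 7B end-point); then PPh3, −78 °C → rt
Reagents that add atoms: ozone, [O-][O+]=O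
Why: Ozonolysis (Criegee mechanism) is chemoselective because ozone attacks the electron-rich trisubstituted 6,7-alkene much faster than the ester-deactivated 2,3-alkene and the dye end-point stops the addition there; no stereocentre is formed.

Step 2
Reactants: 3 methyl (2E)-3-methyl-6-oxohex-2-enoate; 4 prenylmagnesium chloride (3-methylbut-2-en-1-ylmagnesium chloride)
Product: 7 methyl (2E,6R)-6-hydroxy-3,7,7-trimethylnona-2,8-dienoate, via prenylborane 5 (not isolated), via borinate 6 (not isolated)
Conditions: 4, (−)-Ipc2BOMe [Ipc from (+)-α-pinene], Et2O, −78 °C → rt; then 3, −78 °C; NaBO3·4H2O, THF/H2O, rt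
Reagents that add atoms: none
Why: Brown asymmetric prenylboration: the allylborane adds through its γ-carbon in a chair Zimmerman–Traxler transition state (reverse-prenyl unit, quaternary C4), and the Ipc groups derived from (+)-α-pinene direct it to the Si face of the aldehyde, which sets C3 as R while the ester stays inert at −78 °C.

Step 3
Reactants: 7 methyl (2E,6R)-6-hydroxy-3,7,7-trimethylnona-2,8-dienoate
Product: 8 methyl (2E,6R)-6-[(tert-butyldimethylsilyl)oxy]-3,7,7-trimethylnona-2,8-dienoate
Conditions: TBSOTf, 2,6-lutidine, CH2Cl2, −78 → 0 °C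
Reagents that add atoms: tert-butyldimethylsilyl triflate, CC(C)(C)[Si](C)(C)OS(=O)(=O)C(F)(F)F
Why: Silylation with the silyl triflate and 2,6-lutidine is the standard protection of a hindered neopentyl-type secondary alcohol and does not touch C3.

Step 4
Reactants: 8 methyl (2E,6R)-6-[(tert-butyldimethylsilyl)oxy]-3,7,7-trimethylnona-2,8-dienoate
Product: 10 methyl (2E,6R)-6-[(tert-butyldimethylsilyl)oxy]-3,7,7-trimethyl-8-oxooct-2-enoate, via vicinal diol 9 (not isolated)
Conditions: OsO4 (2 mol%), NaIO4, 2,6-lutidine, 1,4-dioxane/H2O (3:1), rt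
Reagents that add atoms: osmium tetroxide (catalytic oxygen carrier), O=[Os](=O)(=O)=O; sodium periodate, [Na+].[O-]I(=O)(=O)=O
Why: Lemieux–Johnson cleavage: OsO4 dihydroxylates the monosubstituted vinyl group in preference to the trisubstituted, ester-deactivated 2,3-alkene and periodate cleaves the diol, giving an α-quaternary aldehyde that can neither epimerise nor eliminate.

Step 5
Reactants: 10 methyl (2E,6R)-6-[(tert-butyldimethylsilyl)oxy]-3,7,7-trimethyl-8-oxooct-2-enoate; 11 diethyl (2-oxobutyl)phosphonate
Product: 12 methyl (2E,6R,8E)-6-[(tert-butyldimethylsilyl)oxy]-3,7,7-trimethyl-10-oxododeca-2,8-dienoate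
Conditions: Ba(OH)2·8H2O, THF/H2O (40:1), rt → 40 °C
Reagents that add atoms: none
Why: Horner–Wadsworth–Emmons olefination of a β-ketophosphonate under mild Ba(OH)2 conditions gives the E enone, and the aldehyde has no α-hydrogen and a protected β-oxygen, so aldol and retro-aldol pathways are closed.

Step 6
Reactants: 12 methyl (2E,6R,8E)-6-[(tert-butyldimethylsilyl)oxy]-3,7,7-trimethyl-10-oxododeca-2,8-dienoate
Product: 13 methyl (2E,6R,8E,10Z)-6,10-bis[(tert-butyldimethylsilyl)oxy]-3,7,7-trimethyldodeca-2,8,10-trienoate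
Conditions: TBSOTf, Et3N, CH2Cl2, −78 → 0 °C; chromatography on Et3N-deactivated silica
Reagents that add atoms: tert-butyldimethylsilyl triflate, CC(C)(C)[Si](C)(C)OS(=O)(=O)C(F)(F)F
Why: Soft enolisation (silyl triflate and amine) of the ethyl ketone can only occur at C8 because C4 is quaternary, which gives the cross-conjugated 2-silyloxydiene, and as with other ethyl ketones the Z enol ether (C17 anti to the vinyl group) should be favoured while the ester is not enolised.

Step 7
Reactants: 13 methyl (2E,6R,8E,10Z)-6,10-bis[(tert-butyldimethylsilyl)oxy]-3,7,7-trimethyldodeca-2,8,10-trienoate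
Product: 14 methyl (1R,2S,4aS,6R,8aR)-3,6-bis[(tert-butyldimethylsilyl)oxy]-2,5,5,8a-tetramethyl-1,2,4a,5,6,7,8,8a-octahydronaphthalene-1-carboxylate (labdane 3R,5S,8S,9R,10R)
Conditions: PhMe (0.01 M), BHT (cat.), 185 °C, sealed base-washed tube, 36 h
Reagents that add atoms: none
Why: A concerted, suprafacial thermal [4+2] cycloaddition joins the 10Z 2-silyloxydiene C5=C6–C7=C8 to the E enoate C9=C10; the closest known reaction type is the terminally tethered (type 1) intramolecular Diels–Alder reaction of 2-silyloxy-substituted 1,7,9-decatrienes with an ester-activated dienophile. Ring B closes as the new cyclohexene through both new bonds (C8–C9 and C5–C10, with the enol ether now at C6=C7), and ring A closes in the fused mode because the four-carbon chain C1–C4 ties dienophile carbon C10 to diene terminus C5 in a chair-shaped six-membered array. C9 and C10 follow from the E geometry of the enoate (C11 ends cis to C20), C5 from the transition state with the ester endo and the tether exo (H5 ends trans to C20, hence the trans-decalin), and C8 from the Z enol ether, whose outward C17 ends cis to C11 and is erased in steps 8 and 9. Which enantiomeric series forms is decided by the 3R silyloxy group, which sits equatorial on the chair-shaped tether so that C10 is delivered to one face of the diene and the C3 oxygen ends cis to C20. The step therefore needs endo and diene-face selectivity, which the secondary overlap of the ester with C7, the staggered exo tether and the equatorial preference at C3 should provide, with the C4 gem-dimethyl group pre-organising the tether. Because the C7 oxygen polarises the diene toward C8, which must bond to the ester α-carbon C9, the tether and not the electronics fixes the orientation, so prolonged heating of the acid-free solution with a radical inhibitor is expected to be necessary.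

Step 8
Reactants: 14 Diels–Alder adduct (C7 silyl enol ether)
Product: 16 methyl 6-[(tert-butyldimethylsilyl)oxy]-2,5,5,8a-tetramethyl-3-oxodecahydronaphthalene-1-carboxylate (C7 ketone; C17 equatorial and trans to the C11 ester; C3, C5, C9, C10 as in 14), via axial-methyl ketone 15 (not isolated)
Conditions: TBAF, THF, 0 °C; then K2CO3, MeOH, rt
Reagents that add atoms: none
Why: Fluoride desilylation cleaves the enol silyl ether far faster than the hindered C3 alkyl silyl ether and gives the ketone by protonation at C6, after which carbonate equilibrates C8 through the enolate to the equatorial methyl (thermodynamic epimerisation, relief of the C17/C20 syn-diaxial contact).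

Step 9
Reactants: 16 C7 ketone
Product: 17 methyl 6-[(tert-butyldimethylsilyl)oxy]-2,5,5,8a-tetramethyl-3-{[(trifluoromethyl)sulfonyl]oxy}-1,4,4a,5,6,7,8,8a-octahydronaphthalene-1-carboxylate (C7=C8 enol triflate; C3, C5, C9, C10 as in 14)
Conditions: Tf2O, 2,6-di-tert-butyl-4-methylpyridine, CH2Cl2, 0 °C → rt
Reagents that add atoms: triflic anhydride, O=S(=O)(OS(=O)(=O)C(F)(F)F)C(F)(F)F
Why: Direct triflation of a 2-alkylcyclohexanone with Tf2O and a hindered pyridine proceeds through the O-triflyl oxocarbenium ion, which loses the axial C8 proton to give mainly the more substituted (thermodynamic) C7=C8 enol triflate, while C9 is not enolised and the silyl ether survives the buffered medium.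

Step 10
Reactants: 17 C7=C8 enol triflate
Product: 18 methyl 6-[(tert-butyldimethylsilyl)oxy]-2,5,5,8a-tetramethyl-1,4,4a,5,6,7,8,8a-octahydronaphthalene-1-carboxylate (C7=C8 alkene, C11 methyl ester; ring centres as in the target)
Conditions: Pd(OAc)2 (5 mol%), PPh3, HCO2H, n-Bu3N, DMF, 60 °C
Reagents that add atoms: none
Why: Palladium-catalysed formate reduction of an enol triflate (oxidative addition to zerovalent palladium, formate-to-hydride exchange with loss of CO2, reductive elimination) replaces the triflate by hydrogen without moving the double bond, which fixes the C7=C8 alkene.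

Step 11
Reactants: 18 C11 methyl ester with C7=C8
Product: 19 C11 primary alcohol {[6-[(tert-butyldimethylsilyl)oxy]-2,5,5,8a-tetramethyl-1,4,4a,5,6,7,8,8a-octahydronaphthalen-1-yl]methanol; ring centres as in the target}
Conditions: LiAlH4, Et2O, 0 °C
Reagents that add atoms: none
Why: Hydride reduction of the hindered ester with LiAlH4 gives the primary C11 alcohol and leaves the non-conjugated C7=C8 alkene, the silyl ether and C9 unchanged.

Step 12
Reactants: 19 C11 alcohol
Product: 20 C11 phenyl sulfide (19 with OH replaced by SPh)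
Conditions: PhSSPh, n-Bu3P, pyridine, rt → 60 °C
Reagents that add atoms: diphenyl disulfide, c1ccc(SSc2ccccc2)cc1
Why: Hata reaction: the alcohol is activated as an alkoxyphosphonium salt and displaced by benzenethiolate in an SN2 step at the primary C11, a thiolate being nucleophilic enough for this β-branched centre, and no stereocentre is involved.

Step 13
Reactants: 20 C11 phenyl sulfide
Product: 22 C11 phenyl sulfone, via sulfoxide 21 (not isolated)
Conditions: (NH4)6Mo7O24·4H2O (10 mol%), 30% H2O2, EtOH/THF, 0 °C → rt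
Reagents that add atoms: hydrogen peroxide, OO
Why: Molybdate-catalysed peroxide oxidation takes the sulfide through the sulfoxide to the sulfone much faster than it epoxidises the trisubstituted alkene, so the C7=C8 bond survives.

Step 14
Reactants: 23 3-methylbut-2-en-1-ol (prenol)
Product: 24 tert-butyldimethyl[(3-methylbut-2-en-1-yl)oxy]silane
Conditions: TBSCl, imidazole, CH2Cl2, rt
Reagents that add atoms: tert-butyldimethylsilyl chloride, CC(C)(C)[Si](C)(C)Cl
Why: Standard silylation of a primary allylic alcohol with the silyl chloride and imidazole.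

Step 15
Reactants: 24 tert-butyldimethyl[(3-methylbut-2-en-1-yl)oxy]silane
Product: 25 (2E)-4-[(tert-butyldimethylsilyl)oxy]-2-methylbut-2-en-1-ol
Conditions: SeO2 (cat.), t-BuOOH, CH2Cl2, 0 °C → rt
Reagents that add atoms: selenium dioxide (catalytic oxygen carrier), O=[Se]=O; tert-butyl hydroperoxide, CC(C)(C)OO
Why: Riley allylic oxidation with catalytic SeO2 and the hydroperoxide (ene reaction, then 2,3-sigmatropic shift) oxidises selectively the methyl group trans to the CH2O chain of the trisubstituted alkene, which gives the E allylic alcohol and thereby the later 13E geometry.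

Step 16
Reactants: 25 (2E)-4-[(tert-butyldimethylsilyl)oxy]-2-methylbut-2-en-1-ol
Product: 26 {[(2E)-4-bromo-3-methylbut-2-en-1-yl]oxy}(tert-butyl)dimethylsilane (C12–C15 bromide)
Conditions: CBr4, PPh3, CH2Cl2, 0 °C
Reagents that add atoms: carbon tetrabromide, BrC(Br)(Br)Br
Why: Appel bromination converts the primary allylic alcohol into the bromide by SN2 displacement of the phosphonium-activated oxygen under neutral conditions, without allylic transposition, loss of the E geometry or loss of the silyl ether.

Step 17
Reactants: 22 C11 phenyl sulfone; 26 C12–C15 bromide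
Product: 28 C11-alkylated sulfone (C11 epimers; side chain C12–C15 attached, 13E), via lithiated sulfone 27 (not isolated)
Conditions: n-BuLi, THF, −78 °C; then 26, DMPU, −78 → −30 °C
Reagents that add atoms: none
Why: Alkylation of the α-lithiated sulfone with the primary allylic bromide (SN2) forms the C11–C12 bond, and the new C11 centre arises as a mixture that is of no consequence because the sulfonyl group is removed in step 18.

Step 18
Reactants: 28 C11-alkylated sulfone
Product: 29 3,15-bis-O-TBS ether of ent-labda-7,13E-diene-3β,15-diol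
Conditions: Na/Hg (6% Na), Na2HPO4, MeOH/THF, −20 → 0 °C
Reagents that add atoms: none
Why: Reductive desulfonylation with sodium amalgam (electron transfer, loss of benzenesulfinate, protonation of the C11 carbanion in the phosphate-buffered medium) removes the sulfonyl group, and because the sulfone is homoallylic and not allylic the C13=C14 bond keeps its position and E geometry.

Step 19
Reactants: 29 bis-silyl ether
Product: 31 (2E)-5-[(1R,4aS,6R,8aS)-6-hydroxy-2,5,5,8a-tetramethyl-1,4,4a,5,6,7,8,8a-octahydronaphthalen-1-yl]-3-methylpent-2-en-1-ol (ent-labda-7,13E-diene-3β,15-diol), via 3-O-silyl alcohol 30 (not isolated)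
Conditions: TBAF (excess), THF, 60 °C
Reagents that add atoms: none
Why: Fluoride-mediated desilylation removes the primary allylic silyl ether quickly and the hindered C3 silyl ether on heating, at a stage where no ester or other base-sensitive group is present and no stereocentre is affected.

Step 20
Reactants: 32 16-bromohexadecan-1-ol
Product: 33 [(16-bromohexadecyl)oxy](tert-butyl)dimethylsilane
Conditions: TBSCl, imidazole, DMF, rt
Reagents that add atoms: tert-butyldimethylsilyl chloride, CC(C)(C)[Si](C)(C)Cl
Why: Standard silylation of a primary alcohol with the silyl chloride and imidazole, which leaves the primary bromide untouched.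

Step 21
Reactants: 33 [(16-bromohexadecyl)oxy](tert-butyl)dimethylsilane; 34 16-bromohexadecanoic acid
Product: 37 32-[(tert-butyldimethylsilyl)oxy]dotriacontanoic acid, via Grignard reagent 35 (not isolated), via magnesium carboxylate 36 (not isolated)
Conditions: 33, Mg, THF, 45 °C; 34, MeMgCl, THF, −20 °C; combine, Li2CuCl4 (3 mol%), THF, −20 °C → rt; cold aq. HCl to pH 3
Reagents that add atoms: none
Why: Kochi-type copper-catalysed cross-coupling of an alkyl Grignard reagent with a primary alkyl bromide joins the two C16 chains, the carboxylic acid being masked in the flask as its magnesium salt and the silyl ether tolerating Grignard formation.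

Step 22
Reactants: 31 ent-labda-7,13E-diene-3β,15-diol; 37 32-[(tert-butyldimethylsilyl)oxy]dotriacontanoic acid
Product: 39 C15 ester of 31 with 37 (C3 hydroxyl free, ω-hydroxyl as TBS ether), via O-acylisourea 38 (not isolated)
Conditions: EDC·HCl, DMAP (cat.), CH2Cl2, 0 °C → rt
Reagents that add atoms: none
Why: Steglich-type carbodiimide esterification acylates the unhindered primary allylic C15 hydroxyl much faster than the secondary C3 hydroxyl flanked by the C4 gem-dimethyl group, so about one equivalent of acid should give the C15 monoester without touching a stereocentre.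

Step 23
Reactants: 39 C15 ester with ω-TBS ether
Product: 40 (2E)-5-[(1R,4aS,6R,8aS)-6-hydroxy-2,5,5,8a-tetramethyl-1,4,4a,5,6,7,8,8a-octahydronaphthalen-1-yl]-3-methylpent-2-en-1-yl 32-hydroxydotriacontanoate (target, CNP0253650.1)
Conditions: HF·pyridine, pyridine, THF, 0 °C → rt
Reagents that add atoms: none
Why: Buffered HF·pyridine cleaves the primary silyl ether (Si–F bond formation) under conditions to which the allylic ester, both alkenes and the free C3 alcohol are stable, which gives the target.

Compound list

1 | methyl geranate, methyl (2E)-3,7-dimethylocta-2,6-dienoate | COC(=O)/C=C(\C)CCC=C(C)C | starting material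
2 | ozonide (1,2,4-trioxolane) of 1 at the 6,7-alkene | COC(=O)/C=C(\C)CCC1OOC(C)(C)O1 | intermediate (not isolated)
3 | methyl (2E)-3-methyl-6-oxohex-2-enoate | COC(=O)/C=C(\C)CCC=O | intermediate
4 | prenylmagnesium chloride (3-methylbut-2-en-1-ylmagnesium chloride) | CC(C)=CC[Mg]Cl | starting material
5 | B-(3-methylbut-2-en-1-yl)bis(isopinocampheyl)borane, Ipc from (+)-α-pinene | CC(C)=CCB([C@@H]1C[C@@H]2C[C@H]([C@H]1C)C2(C)C)[C@@H]1C[C@@H]2C[C@H]([C@H]1C)C2(C)C | intermediate (not isolated)
6 | bis(isopinocampheyl)borinate of alcohol 7 | COC(=O)/C=C(\C)CC[C@@H](OB([C@@H]1C[C@@H]2C[C@H]([C@H]1C)C2(C)C)[C@@H]1C[C@@H]2C[C@H]([C@H]1C)C2(C)C)C(C)(C)C=C | intermediate (not isolated)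
7 | methyl (2E,6R)-6-hydroxy-3,7,7-trimethylnona-2,8-dienoate | COC(=O)/C=C(\C)CC[C@@H](O)C(C)(C)C=C | intermediate
8 | methyl (2E,6R)-6-[(tert-butyldimethylsilyl)oxy]-3,7,7-trimethylnona-2,8-dienoate | COC(=O)/C=C(\C)CC[C@@H](O[Si](C)(C)C(C)(C)C)C(C)(C)C=C | intermediate
9 | methyl (2E,6R)-6-[(tert-butyldimethylsilyl)oxy]-8,9-dihydroxy-3,7,7-trimethylnon-2-enoate (C8 epimers) | COC(=O)/C=C(\C)CC[C@@H](O[Si](C)(C)C(C)(C)C)C(C)(C)C(O)CO | intermediate (not isolated)
10 | methyl (2E,6R)-6-[(tert-butyldimethylsilyl)oxy]-3,7,7-trimethyl-8-oxooct-2-enoate | COC(=O)/C=C(\C)CC[C@@H](O[Si](C)(C)C(C)(C)C)C(C)(C)C=O | intermediate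
11 | diethyl (2-oxobutyl)phosphonate | CCC(=O)CP(=O)(OCC)OCC | starting material
12 | methyl (2E,6R,8E)-6-[(tert-butyldimethylsilyl)oxy]-3,7,7-trimethyl-10-oxododeca-2,8-dienoate | COC(=O)/C=C(\C)CC[C@@H](O[Si](C)(C)C(C)(C)C)C(C)(C)/C=C/C(=O)CC | intermediate
13 | methyl (2E,6R,8E,10Z)-6,10-bis[(tert-butyldimethylsilyl)oxy]-3,7,7-trimethyldodeca-2,8,10-trienoate (key-step precursor) | COC(=O)/C=C(\C)CC[C@@H](O[Si](C)(C)C(C)(C)C)C(C)(C)/C=C/C(O[Si](C)(C)C(C)(C)C)=C/C | intermediate
14 | methyl (1R,2S,4aS,6R,8aR)-3,6-bis[(tert-butyldimethylsilyl)oxy]-2,5,5,8a-tetramethyl-1,2,4a,5,6,7,8,8a-octahydronaphthalene-1-carboxylate (key-step product; trans-fused; C20, C11, C17 and the C3 oxygen on one face, H5 on the other) | C[C@@H]1C(O[Si](C)(C)C(C)(C)C)=C[C@@H]2C(C)(C)[C@H](O[Si](C)(C)C(C)(C)C)CC[C@@]2(C)[C@@H]1C(=O)OC | intermediate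
15 | C7 ketone with C8 as in 14 (C17 axial, cis to C11 and C20) | C[C@@H]1C(=O)C[C@@H]2C(C)(C)[C@H](O[Si](C)(C)C(C)(C)C)CC[C@@]2(C)[C@@H]1C(=O)OC | intermediate (not isolated)
16 | methyl 6-[(tert-butyldimethylsilyl)oxy]-2,5,5,8a-tetramethyl-3-oxodecahydronaphthalene-1-carboxylate (C7 ketone; C17 equatorial, trans to C11; other centres as in 14) | C[C@H]1C(=O)C[C@@H]2C(C)(C)[C@H](O[Si](C)(C)C(C)(C)C)CC[C@@]2(C)[C@@H]1C(=O)OC | intermediate
17 | C7=C8 enol triflate of 16 | CC1=C(OS(=O)(=O)C(F)(F)F)C[C@@H]2C(C)(C)[C@H](O[Si](C)(C)C(C)(C)C)CC[C@@]2(C)[C@@H]1C(=O)OC | intermediate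
18 | methyl 6-[(tert-butyldimethylsilyl)oxy]-2,5,5,8a-tetramethyl-1,4,4a,5,6,7,8,8a-octahydronaphthalene-1-carboxylate (C7=C8, C11 ester; ring centres as in the target) | CC1=CC[C@@H]2C(C)(C)[C@H](O[Si](C)(C)C(C)(C)C)CC[C@@]2(C)[C@@H]1C(=O)OC | intermediate
19 | C11 alcohol from 18 (3R silyl ether, C7=C8) | CC1=CC[C@@H]2C(C)(C)[C@H](O[Si](C)(C)C(C)(C)C)CC[C@@]2(C)[C@@H]1CO | intermediate
20 | C11 phenyl sulfide | CC1=CC[C@@H]2C(C)(C)[C@H](O[Si](C)(C)C(C)(C)C)CC[C@@]2(C)[C@@H]1CSc1ccccc1 | intermediate
21 | C11 phenyl sulfoxide (sulfur epimers) | CC1=CC[C@@H]2C(C)(C)[C@H](O[Si](C)(C)C(C)(C)C)CC[C@@]2(C)[C@@H]1CS(=O)c1ccccc1 | intermediate (not isolated)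
22 | C11 phenyl sulfone | CC1=CC[C@@H]2C(C)(C)[C@H](O[Si](C)(C)C(C)(C)C)CC[C@@]2(C)[C@@H]1CS(=O)(=O)c1ccccc1 | intermediate
23 | 3-methylbut-2-en-1-ol (prenol) | CC(C)=CCO | starting material
24 | tert-butyldimethyl[(3-methylbut-2-en-1-yl)oxy]silane | CC(C)=CCO[Si](C)(C)C(C)(C)C | intermediate
25 | (2E)-4-[(tert-butyldimethylsilyl)oxy]-2-methylbut-2-en-1-ol | OC/C(C)=C/CO[Si](C)(C)C(C)(C)C | intermediate
26 | {[(2E)-4-bromo-3-methylbut-2-en-1-yl]oxy}(tert-butyl)dimethylsilane | BrC/C(C)=C/CO[Si](C)(C)C(C)(C)C | intermediate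
27 | C11-lithiated sulfone from 22 | CC1=CC[C@@H]2C(C)(C)[C@H](O[Si](C)(C)C(C)(C)C)CC[C@@]2(C)[C@@H]1C([Li])S(=O)(=O)c1ccccc1 | intermediate (not isolated)
28 | C11-alkylated sulfone (C11 epimers; 13E side chain with C15 TBS ether) | CC1=CC[C@@H]2C(C)(C)[C@H](O[Si](C)(C)C(C)(C)C)CC[C@@]2(C)[C@@H]1C(C/C(C)=C/CO[Si](C)(C)C(C)(C)C)S(=O)(=O)c1ccccc1 | intermediate
29 | 3,15-bis-O-TBS ether of ent-labda-7,13E-diene-3β,15-diol | CC1=CC[C@@H]2C(C)(C)[C@H](O[Si](C)(C)C(C)(C)C)CC[C@@]2(C)[C@@H]1CC/C(C)=C/CO[Si](C)(C)C(C)(C)C | intermediate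
30 | 3-O-TBS ether of ent-labda-7,13E-diene-3β,15-diol (C15 hydroxyl free) | CC1=CC[C@@H]2C(C)(C)[C@H](O[Si](C)(C)C(C)(C)C)CC[C@@]2(C)[C@@H]1CC/C(C)=C/CO | intermediate (not isolated)
31 | (2E)-5-[(1R,4aS,6R,8aS)-6-hydroxy-2,5,5,8a-tetramethyl-1,4,4a,5,6,7,8,8a-octahydronaphthalen-1-yl]-3-methylpent-2-en-1-ol (ent-labda-7,13E-diene-3β,15-diol) | CC1=CC[C@@H]2C(C)(C)[C@H](O)CC[C@@]2(C)[C@@H]1CC/C(C)=C/CO | intermediate
32 | 16-bromohexadecan-1-ol | OCCCCCCCCCCCCCCCCBr | starting material
33 | [(16-bromohexadecyl)oxy](tert-butyl)dimethylsilane | CC(C)(C)[Si](C)(C)OCCCCCCCCCCCCCCCCBr | intermediate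
34 | 16-bromohexadecanoic acid | OC(=O)CCCCCCCCCCCCCCCBr | starting material
35 | {16-[(tert-butyldimethylsilyl)oxy]hexadecyl}magnesium bromide | CC(C)(C)[Si](C)(C)OCCCCCCCCCCCCCCCC[Mg]Br | intermediate (not isolated)
36 | chloromagnesium 16-bromohexadecanoate | Cl[Mg]OC(=O)CCCCCCCCCCCCCCCBr | intermediate (not isolated)
37 | 32-[(tert-butyldimethylsilyl)oxy]dotriacontanoic acid | OC(=O)CCCCCCCCCCCCCCCCCCCCCCCCCCCCCCCO[Si](C)(C)C(C)(C)C | intermediate
38 | O-acylisourea of 37 with EDC | CCN=C(NCCCN(C)C)OC(=O)CCCCCCCCCCCCCCCCCCCCCCCCCCCCCCCO[Si](C)(C)C(C)(C)C | intermediate (not isolated)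
39 | C15 ester of 31 with 37 (C3 hydroxyl free, ω-TBS ether) | CC1=CC[C@@H]2C(C)(C)[C@H](O)CC[C@@]2(C)[C@@H]1CC/C(C)=C/COC(=O)CCCCCCCCCCCCCCCCCCCCCCCCCCCCCCCO[Si](C)(C)C(C)(C)C | intermediate
40 | (2E)-5-[(1R,4aS,6R,8aS)-6-hydroxy-2,5,5,8a-tetramethyl-1,4,4a,5,6,7,8,8a-octahydronaphthalen-1-yl]-3-methylpent-2-en-1-yl 32-hydroxydotriacontanoate | CC1=CC[C@@H]2C(C)(C)[C@H](O)CC[C@@]2(C)[C@@H]1CC/C(C)=C/COC(=O)CCCCCCCCCCCCCCCCCCCCCCCCCCCCCCCO | target

Total step count: 23 steps.
Longest linear sequence: 18 steps from methyl geranate (steps 1–13, 17–19, 22, 23). The C12–C15 bromide takes 3 steps (14–16) and the C32 acid 2 steps (20, 21).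

Steps most likely to fail

1. Step 7. The cyclisation may lose endo control at the temperature that the trisubstituted dienophile demands: closure through the ester-exo transition state leads into the cis-fused series. Slow cycloaddition may also let desilylation of the dienol ether compete. Fallback: it sets out again from 13. The cycloaddition is run as in step 7, and the cis-fused adduct F1 (C5 and C8 epimer of 14 with the same C9 and C10) is separated and dehydrogenated by Saegusa–Ito oxidation (Pd(OAc)2, MeCN, rt) to the C5=C6 enone F2, which erases C5. Hydrogenation (H2, Pd/C, EtOAc) from the face opposite the axial C20 and C4 methyl groups should then place H5 trans to C20 and give ketone 16, where the route is rejoined. The ring fusion is then fixed by a hydrogenation and no longer by the cycloaddition.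

2. Step 9. Proton loss from C6 instead of C8 in the O-triflyl oxocarbenium ion would divert material into the C6=C7 triflate. Fallback: it sets out from 16. Equilibrating silylation (TMSCl, NaI, Et3N, MeCN, rt) gives the thermodynamic trimethylsilyl enol ether F3 (C7=C8), so the regiochemistry is settled by equilibration before the triflyl group is introduced. CsF and PhNTf2 in DME then convert F3 into enol triflate 17, where the route is rejoined.

3. Step 12. Displacement at C11, which is flanked by C9 and the quaternary C10, may be too slow, so that the alkoxyphosphonium intermediate reverts to the alcohol or eliminates. Fallback: the roles of the coupling partners are reversed, setting out from 19. Tf2O and pyridine (CH2Cl2, −78 °C) give the C11 triflate F4. Bromide 26 and PhSO2Na (DMF, rt) give the allylic sulfone F5, which n-BuLi (THF, −78 °C) converts into the lithiated allylic sulfone F6. F6 displaces the triflate of F4 to give the C12 sulfone F7, and palladium-catalysed hydride desulfonylation ([1,3-bis(diphenylphosphino)propane]PdCl2, LiBHEt3, THF, 0 °C) gives bis-silyl ether 29, where the route is rejoined; steps 13, 17 and 18 are then not needed.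

Further compounds

F1 | step 7 | cis-fused Diels–Alder adduct (C5 and C8 epimer of 14) | C[C@H]1C(O[Si](C)(C)C(C)(C)C)=C[C@H]2C(C)(C)[C@H](O[Si](C)(C)C(C)(C)C)CC[C@@]2(C)[C@@H]1C(=O)OC
F2 | step 7 | C5=C6 enone (7-oxo; C17 trans to the C11 ester) | C[C@H]1C(=O)C=C2C(C)(C)[C@H](O[Si](C)(C)C(C)(C)C)CC[C@@]2(C)[C@@H]1C(=O)OC
F3 | step 9 | thermodynamic trimethylsilyl enol ether of 16 (C7=C8) | CC1=C(O[Si](C)(C)C)C[C@@H]2C(C)(C)[C@H](O[Si](C)(C)C(C)(C)C)CC[C@@]2(C)[C@@H]1C(=O)OC
F4 | step 12 | C11 triflate of 19 | CC1=CC[C@@H]2C(C)(C)[C@H](O[Si](C)(C)C(C)(C)C)CC[C@@]2(C)[C@@H]1COS(=O)(=O)C(F)(F)F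
F5 | step 12 | tert-butyldimethyl{[(2E)-3-methyl-4-(phenylsulfonyl)but-2-en-1-yl]oxy}silane | O=S(=O)(C/C(C)=C/CO[Si](C)(C)C(C)(C)C)c1ccccc1
F6 | step 12 | lithiated allylic sulfone from F5 | O=S(=O)(C([Li])/C(C)=C/CO[Si](C)(C)C(C)(C)C)c1ccccc1
F7 | step 12 | C12 phenylsulfonyl derivative of 29 (C12 epimers) | CC1=CC[C@@H]2C(C)(C)[C@H](O[Si](C)(C)C(C)(C)C)CC[C@@]2(C)[C@@H]1CC(/C(C)=C/CO[Si](C)(C)C(C)(C)C)S(=O)(=O)c1ccccc1
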